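The rate constants stand for no real mixture.

Z.G forms from Z and G faster than J does, by a factor of 13.5, yet Z.G also falls back to Z and G faster than J, by a factor of 117.

    G + L → G.L (k1 = 0.11 L mol⁻¹ s⁻¹)
    2 G → G2 (k2 = 0.0052 L mol⁻¹ s⁻¹)
    Z + G ⇌ J (K3 = 51 L mol⁻¹, k3 = 0.0062 L mol⁻¹ s⁻¹)
    Z + G ⇌ Z.G (K4 = 5.9 L mol⁻¹, k4 = 0.084 L mol⁻¹ s⁻¹)

| flask | Z | G | L | remark | time |
|---|---|---|---|---|---|
| teal | 0.10 M | 0.150 M | 0.0300 M | one stirred flow tank at steady state, fed with the mixture as stated, mean residence time 12 min |  |
| ochre | 0.10 M | 0.150 M | 0.0300 M | one stirred flow tank at steady state, fed with the mixture as stated, mean residence time 36.0 min |  |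
| red | 0.10 M | 0.150 M | 0.0300 M | plug flow through a tube for 12 min, no back-mixing | 12 min |
| amber | 0.10 M | 0.150 M | 0.0300 M | a closed flask charged with all of it at once and left for 12 min | 12 min |

- for a step with 2 of a species take k times the square, and two of it per event
- the stated concentrations are those of everything mixed, before any reaction; amounts are the same in each set-up
- run time (red): 12 min

- the set-up with the highest share of Z.G in all that became Z.G or J, at the outlet or at the end ("none" if the first two lie within 2 percentage points) (teal / ochre / red / amber / none)
- share of Z.G in all that became Z.G or J, at the outlet or at the end, teal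
- share of Z.G in all that became Z.G or J, at the outlet or at the end, ochre
- share of Z.G in all that became Z.G or J, at the outlet or at the end, red
- share of Z.G in all that became Z.G or J, at the outlet or at the end, amber

Even odds, with equal fractions of the charge leaving as Z.G and as J, make the zero of the scale. In teal at steady state, each product forms at its forward constant times the same product of Z and G and leaves by washout at 0.00139 s⁻¹. With the two main steps taken one-way, the odds are therefore the ratio of the forward constants, 13.5, a share of 93.1%. Letting Z.G return at 0.0142 s⁻¹, about ten times the washout in teal, brings the odds down to 1.20, a share of 54.5%. J returns at 1.22 × 10⁻⁴ s⁻¹, much more slowly than teal washes it out, and adding this return lifts the result to 1.31. This is the tank odds, the fraction of the charge leaving as Z.G per fraction leaving as J, a selectivity factor for a tank, and in teal it gives a share of 56.7%. The remaining steps consume G, which stands in both formation rates alike, so they cancel from the odds. Red and amber have no washout, and their Z and G change with time, so this reckoning stops short of them.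

The forecast names teal as best, with 56.7% for teal, 35% for ochre, 50% for red and 50% for amber, holding for the tanks that “the share does not depend on G or L”.

The simulation gives 56.7% for teal, 35.0% for ochre, 50.0% for red and 50.0% for amber, so teal stands highest. At the outlet of teal, 20.7% of the charged Z is Z.G and 15.8% is J, a ratio read as 1.31, beside the tank odds of 1.31.

In ochre the washout falls to 4.63 × 10⁻⁴ s⁻¹, so the tank odds come to 0.539, below even, a share of 35.0% against the simulated 35.0%. The return of Z.G is the main reason for this low share in ochre: there, Z.G goes back to Z and G 30.8 times as fast as it washes out. With that return struck out, the share in ochre goes from 35.0% to 94.5%, a rise of 59 percentage points.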